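I decided to work in logarithms, since the target forms at a rate proportional to open intermediate times second intermediate, and logarithms turn a product into a sum.

    substrate + partner B → open intermediate (k1 = 0.048 /M/s)
    partner B + partner A → second intermediate (k2 = 0.0042 /M/s)
    open intermediate + second intermediate → target (k3 = 0.0040 /M/s)
    2 open intermediate → homo product (k4 = 0.0010 /M/s)
    gas ⇌ partner A, rate k5*(csat - [partner A]) (k5 = 3.0 × 10⁻⁴ /s, csat = 41 mM)

| flask | substrate | partner B | gas | time |
|---|---|---|---|---|
| south | 0.030 M | 0.110 M | 41 mM (held) | 50 min |
| west | 0.060 M | 0.110 M | 41 mM (held) | 50 min |
| north-east | 0.12 M | 0.110 M | 41 mM (held) | 50 min |

- percentages count the substrate that a species holds: one homo product counts as two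
- for a step with 2 of a species take k times the square, and two of it per event
- at the start none of partner A is dissolved
- "hardly changes" means that all values lie within two and a half points (for a concentration: within two and a half percent of the largest)
- run time (south): 50 min

- [target] at the end for south, west, north-east, in this order
- how that number moves from the first to the last of them (hardly changes / rises, then falls / falls, then rises / falls all the way / rises all the way)

I followed south slowly, writing s for the substrate charge and b for the partner B charge. In the first minutes of south, substrate halves in 2.2 min, far faster than the 25 min partner A takes to halve against partner B. So substrate takes partner B one for one and leaves a surplus, b − s, of 0.0800 M. Meanwhile gas feeds partner A at 0.738 mM/min into a liquid that started with none.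

In the middle of south, dissolved partner A meets that surplus and second intermediate grows. Open intermediate stays near the substrate charge, because its half-life by homo coupling, 278 min, is longer than the 50 min run. Second intermediate accumulates, because its lifetime against open intermediate, 139 min, is also longer than the run.

Towards the end, target is what matters, and I took it as proportional to s(b − s). One percent more substrate adds a percent to the first factor and removes s/(b − s) percent from the second. That gives the local reaction order of target in substrate, n, equal to one minus s/(b − s): 0.625 for south. For west it is −0.200, and it crosses zero at s = b/2, or 0.0550 M. North-east charges more substrate than partner B, by 0.0100 M, so there I expected little target.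

For a size, I let partner A, second intermediate and target grow steadily in turn, which brings in the cube of the time over 6. This gave 0.00223 M for south and 0.00279 M for west.

The forecast gave 0.0012 M, 0.0013 M and 5.000 × 10⁻⁴ M, a row that rises, then falls, on the ground that “more substrate first helps by raising the open intermediate but then hurts by using up partner B”. Its south figure is lower than mine, but its shape is the one my order gave.

The flasks gave 0.00116 M, 0.00139 M and 4.92 × 10⁻⁴ M, a row that rises, then falls. My south size was about twice the result. The local order read for south is 0.54, lower than my 0.625. West's order of −0.200 places that flask just past the top, and the row turns at 0.054 M, less than the west charge of 0.060 M.

Its constants are invented; no experiment stands behind them.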